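**Plan**

- Unit 1 is the 5-hydroxy-7-methoxyflavone half. Unit 2 is the acacetin half, bound through its C8 to C3' of unit 1. The retrosynthesis cuts, in order: the O-protecting groups, C4–C4a of unit 1, the C3'–C8 biaryl bond, then O1–C2 and C2–C1' of unit 1.
- Enabling feature: ring A of unit 1 is a phloroglucinol ring. Held on O1 as the 3,5-dimethoxyphenyl ether of the C2 enol, it has two symmetry-equivalent carbons ortho to O1, each activated by O1 and both methoxy oxygens, so acyl carbon C4 can bond only to the future C4a.
- Forward, first half: unit 2 comes whole from acacetin by benzylation and iodination at C8. Ring B of unit 1 (2-bromo-4-iodophenol) receives C2–C3–C4 as a propiolate, ring A by oxa-Michael addition, and boron at C3'.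
- Forward, second half: Suzuki coupling joins the halves and saponification frees the acid. Ring C of unit 1 closes as the last of the six rings, and BCl3 then removes the three benzyl ethers and the peri 5-methyl ether.
- Stereochemistry: the target has no stereocentre and its biaryl axis is undefined. The only stereo-element on the way is the Z enol ether (oxygen and carboxyl cis), set in the oxa-Michael step and absorbed into the aromatic pyranone.

Key step: step 9

Assumption: a minor E isomer of the enol ethers 9 to 12 is carried along unseparated, because acid equilibration of the double bond in step 9 should bring it to the same product.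

**Step 1**
Reactants: 1 acacetin
Product: 2 5,7-di-O-benzylacacetin
Conditions: BnBr, K2CO3, DMF, 80 °C
Reagents that add atoms: benzyl bromide, BrCc1ccccc1
Why: Williamson ether synthesis in which excess halide and heat in a dipolar aprotic solvent should also alkylate the hydrogen-bonded 5-OH.

**Step 2**
Reactants: 2 5,7-di-O-benzylacacetin
Product: 3 8-iodo-5,7-di-O-benzylacacetin
Conditions: I2, AgOAc, CH2Cl2, rt, dark
Reagents that add atoms: iodine, II
Why: Electrophilic aromatic iodination of a 5,7-dialkoxyflavone should go to C8, which has only one benzyloxy neighbour, whereas C6 lies between two and ring B is deactivated by the pyranone.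

**Step 3**
Reactants: 4 2-bromo-4-iodophenol
Product: 5 1-(benzyloxy)-2-bromo-4-iodobenzene
Conditions: BnBr, K2CO3, acetone, reflux
Reagents that add atoms: benzyl bromide, BrCc1ccccc1
Why: Williamson ether synthesis on an acidic, unhindered phenol, with both halogens inert to carbonate.

**Step 4**
Reactants: 5 1-(benzyloxy)-2-bromo-4-iodobenzene; 6 methyl propiolate
Product: 7 methyl 3-[4-(benzyloxy)-3-bromophenyl]propiolate
Conditions: 6 (slow addition), PdCl2(PPh3)2, CuI, K2CO3, THF, 65 °C
Reagents that add atoms: none
Why: Sonogashira coupling in which zerovalent palladium inserts into the carbon–iodine bond far faster than into the electron-rich ortho-alkoxy carbon–bromine bond, and the inorganic base avoids amine addition to the propiolate.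

**Step 5**
Reactants: 7 methyl 3-[4-(benzyloxy)-3-bromophenyl]propiolate; 8 3,5-dimethoxyphenol
Product: 9 methyl (Z)-3-[4-(benzyloxy)-3-bromophenyl]-3-(3,5-dimethoxyphenoxy)acrylate
Conditions: K2CO3, DMF, 80 °C
Reagents that add atoms: none
Why: Oxa-Michael addition of a phenoxide to an arylpropiolate (first stage of the Ruhemann flavone synthesis), in which anti addition and the preference for the aryl group trans to the ester both favour the Z enol ether.

**Step 6**
Reactants: 9 methyl (Z)-3-[4-(benzyloxy)-3-bromophenyl]-3-(3,5-dimethoxyphenoxy)acrylate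
Product: 10 methyl (Z)-3-[4-(benzyloxy)-3-(pinacolboryl)phenyl]-3-(3,5-dimethoxyphenoxy)acrylate
Conditions: B2pin2, Pd(dppf)Cl2, KOAc, 1,4-dioxane, 90 °C
Reagents that add atoms: bis(pinacolato)diboron, CC1(C)OB(B2OC(C)(C)C(C)(C)O2)OC1(C)C
Why: Miyaura borylation, in which acetate is too weak a base to touch the ester or the enol ether and the trisubstituted acrylate is a poor partner for Heck-type side reactions.

**Step 7**
Reactants: 3 8-iodo-5,7-di-O-benzylacacetin; 10 methyl (Z)-3-[4-(benzyloxy)-3-(pinacolboryl)phenyl]-3-(3,5-dimethoxyphenoxy)acrylate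
Product: 11 methyl (Z)-3-[4-(benzyloxy)-3-(5,7-di-O-benzylacacetin-8-yl)phenyl]-3-(3,5-dimethoxyphenoxy)acrylate
Conditions: Pd(OAc)2, SPhos, K3PO4, toluene/H2O, 90 °C
Reagents that add atoms: none
Why: Suzuki–Miyaura coupling of an 8-iodoflavone with an ortho-alkoxyarylboronate is the established way to the 3',8-biflavone axis, and the bulky electron-rich biarylphosphine suits a tri-ortho-substituted biaryl.

**Step 8**
Reactants: 11 methyl (Z)-3-[4-(benzyloxy)-3-(5,7-di-O-benzylacacetin-8-yl)phenyl]-3-(3,5-dimethoxyphenoxy)acrylate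
Product: 12 (Z)-3-[4-(benzyloxy)-3-(5,7-di-O-benzylacacetin-8-yl)phenyl]-3-(3,5-dimethoxyphenoxy)acrylic acid
Conditions: LiOH, THF/MeOH/H2O, 40 °C; then 1 M HCl, 0 °C
Reagents that add atoms: lithium hydroxide, [Li+].[OH-]
Why: Saponification of a β-aryloxycinnamate is the classical second operation of the Ruhemann sequence, and mild LiOH should leave the flavone of unit 2, the benzyl ethers and the enol ether intact.

**Step 9**
Reactants: 12 (Z)-3-[4-(benzyloxy)-3-(5,7-di-O-benzylacacetin-8-yl)phenyl]-3-(3,5-dimethoxyphenoxy)acrylic acid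
Product: 14 tri-O-benzylputraflavone 5-O-methyl ether, via mixed trifluoroacetic anhydride 13 (not isolated)
Conditions: (CF3CO)2O, CH2Cl2, 0 °C to rt
Reagents that add atoms: none
Why: Trifluoroacetic anhydride converts acid 12 into mixed anhydride 13, whose acyl carbon (or the acylium ion derived from it) is attacked by a carbon ortho to O1 of the dimethoxyphenoxy ring, and loss of trifluoroacetate and a proton gives the 4-pyranone with the new C4–C4a bond. The closest known reactions are the acid-mediated cyclisation of β-aryloxycinnamic acids to flavones (Ruhemann synthesis) and Friedel–Crafts acylations of activated arenes by carboxylic acids with trifluoroacetic anhydride. Ring C of unit 1 (O1–C2–C3–C4–C4a–C8a) closes in the 6-exo-trig mode at the acyl carbon, with the carbonyl oxygen staying outside the ring. No stereocentre is formed; the Z geometry holds the acyl group next to the phenoxy ring, and any E isomer should equilibrate through C3 protonation by the liberated trifluoroacetic acid. The step needs site selectivity on the phenoxy ring, which the substrate secures because the two ortho carbons are symmetry-equivalent, each is ortho to O1, ortho to one methoxy group and para to the other, and the para carbon cannot be reached. Competing arenes are poor nucleophiles (ring A of unit 2 is deactivated by its carbonyl, and the ortho carbons of ring B are meta to the benzyloxy group, so indenone closure should not compete), while a small excess of anhydride at low temperature limits intermolecular trifluoroacetylation.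

**Step 10**
Reactants: 14 tri-O-benzylputraflavone 5-O-methyl ether
Product: 15 putraflavone
Conditions: BCl3, C6HMe5, CH2Cl2, −78 °C to rt; then H2O
Reagents that add atoms: none
Why: Lewis-acid ether cleavage in which BCl3 with pentamethylbenzene as benzyl cation scavenger should remove the three aryl benzyl ethers in the cold and, on warming, the one methyl ether chelated to the C4 carbonyl of unit 1, while the unchelated 7- and 4'''-methyl ethers are inert to BCl3.

**Compound list**

1 | acacetin (5,7-dihydroxy-4'-methoxyflavone) | COc1ccc(-c2cc(=O)c3c(O)cc(O)cc3o2)cc1 | starting material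
2 | 5,7-di-O-benzylacacetin (5,7-bis(benzyloxy)-2-(4-methoxyphenyl)chromen-4-one) | COc1ccc(-c2cc(=O)c3c(OCc4ccccc4)cc(OCc4ccccc4)cc3o2)cc1 | intermediate
3 | 8-iodo-5,7-di-O-benzylacacetin | COc1ccc(-c2cc(=O)c3c(OCc4ccccc4)cc(OCc4ccccc4)c(I)c3o2)cc1 | intermediate
4 | 2-bromo-4-iodophenol | Oc1ccc(I)cc1Br | starting material
5 | 1-(benzyloxy)-2-bromo-4-iodobenzene | Brc1cc(I)ccc1OCc1ccccc1 | intermediate
6 | methyl propiolate | C#CC(=O)OC | starting material
7 | methyl 3-[4-(benzyloxy)-3-bromophenyl]propiolate | COC(=O)C#Cc1ccc(OCc2ccccc2)c(Br)c1 | intermediate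
8 | 3,5-dimethoxyphenol | COc1cc(O)cc(OC)c1 | starting material
9 | methyl (Z)-3-[4-(benzyloxy)-3-bromophenyl]-3-(3,5-dimethoxyphenoxy)acrylate | COc1cc(OC)cc(O/C(=C\C(=O)OC)c2ccc(OCc3ccccc3)c(Br)c2)c1 | intermediate
10 | methyl (Z)-3-[4-(benzyloxy)-3-(4,4,5,5-tetramethyl-1,3,2-dioxaborolan-2-yl)phenyl]-3-(3,5-dimethoxyphenoxy)acrylate | COc1cc(OC)cc(O/C(=C\C(=O)OC)c2ccc(OCc3ccccc3)c(B3OC(C)(C)C(C)(C)O3)c2)c1 | intermediate
11 | methyl (Z)-3-{4-(benzyloxy)-3-[5,7-bis(benzyloxy)-2-(4-methoxyphenyl)-4-oxochromen-8-yl]phenyl}-3-(3,5-dimethoxyphenoxy)acrylate | COc1cc(OC)cc(O/C(=C\C(=O)OC)c2ccc(OCc3ccccc3)c(-c3c(OCc4ccccc4)cc(OCc4ccccc4)c4c(=O)cc(-c5ccc(OC)cc5)oc34)c2)c1 | intermediate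
12 | (Z)-3-{4-(benzyloxy)-3-[5,7-bis(benzyloxy)-2-(4-methoxyphenyl)-4-oxochromen-8-yl]phenyl}-3-(3,5-dimethoxyphenoxy)acrylic acid | COc1cc(OC)cc(O/C(=C\C(=O)O)c2ccc(OCc3ccccc3)c(-c3c(OCc4ccccc4)cc(OCc4ccccc4)c4c(=O)cc(-c5ccc(OC)cc5)oc34)c2)c1 | intermediate
13 | mixed anhydride of acid 12 with trifluoroacetic acid | COc1cc(OC)cc(O/C(=C\C(=O)OC(=O)C(F)(F)F)c2ccc(OCc3ccccc3)c(-c3c(OCc4ccccc4)cc(OCc4ccccc4)c4c(=O)cc(-c5ccc(OC)cc5)oc34)c2)c1 | intermediate
14 | tri-O-benzylputraflavone 5-O-methyl ether (5,7-bis(benzyloxy)-8-[2-(benzyloxy)-5-(5,7-dimethoxy-4-oxochromen-2-yl)phenyl]-2-(4-methoxyphenyl)chromen-4-one) | COc1ccc(-c2cc(=O)c3c(OCc4ccccc4)cc(OCc4ccccc4)c(-c4cc(-c5cc(=O)c6c(OC)cc(OC)cc6o5)ccc4OCc4ccccc4)c3o2)cc1 | intermediate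
15 | putraflavone | COc1ccc(-c2cc(=O)c3c(O)cc(O)c(-c4cc(-c5cc(=O)c6c(O)cc(OC)cc6o5)ccc4O)c3o2)cc1 | target

**Step count**

Total step count: 10. Longest linear sequence: 8 steps (steps 3 to 10, from 2-bromo-4-iodophenol).

**Steps most likely to fail**

**Step 7.** Transmetalation and reductive elimination at the tri-ortho-substituted axis may be slow. Protodeboronation of the electron-rich boronate and hydrodeiodination of the iodide could then overtake the coupling.

The fallback exchanges the roles of the two partners. It sets out from 3, which on Miyaura borylation (B2pin2, Pd(dppf)Cl2, KOAc, 1,4-dioxane, 90 °C) would give 5,7-di-O-benzylacacetin-8-boronic acid pinacol ester F1. This would be coupled directly with bromide 9 (Pd(OAc)2, SPhos, K3PO4, toluene/H2O). Step 6 is then not needed, and the route is rejoined at 11.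

**Step 9.** Three processes may compete before ring closure:
- intermolecular trifluoroacetylation of the activated phenoxy ring;
- acidolysis of the enol ether with loss of the phenol;
- acid-induced loss of benzyl groups.

The fallback builds ring C of unit 1 by O1–C2 closure of a chalcone, away from unit 2. It sets out from 5 and proceeds as follows:
- Iodine–magnesium exchange (iPrMgCl, THF, −20 °C) and quenching with DMF would give 4-(benzyloxy)-3-bromobenzaldehyde F2.
- Claisen–Schmidt condensation with commercial 2'-hydroxy-4',6'-dimethoxyacetophenone (KOH, EtOH) would give (E)-4-benzyloxy-3-bromo-2'-hydroxy-4',6'-dimethoxychalcone F3.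
- Oxidative cyclisation (catalytic I2, DMSO, 130 °C) would give 4'-benzyloxy-3'-bromo-5,7-dimethoxyflavone F4.
- Miyaura borylation would give the 3'-pinacolboronate of that flavone F5.
- Suzuki coupling of F5 with 3 under the conditions of step 7 comes back to the route at 14.

**Step 10.** Partly deprotected boron phenolates may precipitate and stop the cleavage short. Benzyl cations may escape the scavenger and C-benzylate the phloroglucinol rings.

The fallback separates the two tasks and removes the benzyl groups reductively. It sets out from 14. Hydrogenolysis (H2, Pd/C, THF/MeOH, rt) would give 5-O-methylputraflavone F6. Its chelated methyl ether would then be cleaved with AlCl3 in MeCN at reflux followed by dilute HCl, arriving at 15.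

**Further compounds**

F1 | step 7 | 5,7-bis(benzyloxy)-2-(4-methoxyphenyl)-8-(4,4,5,5-tetramethyl-1,3,2-dioxaborolan-2-yl)chromen-4-one | COc1ccc(-c2cc(=O)c3c(OCc4ccccc4)cc(OCc4ccccc4)c(B4OC(C)(C)C(C)(C)O4)c3o2)cc1
F2 | step 9 | 4-(benzyloxy)-3-bromobenzaldehyde | O=Cc1ccc(OCc2ccccc2)c(Br)c1
F3 | step 9 | (E)-3-[4-(benzyloxy)-3-bromophenyl]-1-(2-hydroxy-4,6-dimethoxyphenyl)prop-2-en-1-one | COc1cc(O)c(C(=O)/C=C/c2ccc(OCc3ccccc3)c(Br)c2)c(OC)c1
F4 | step 9 | 2-[4-(benzyloxy)-3-bromophenyl]-5,7-dimethoxychromen-4-one | COc1cc(OC)c2c(=O)cc(-c3ccc(OCc4ccccc4)c(Br)c3)oc2c1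
F5 | step 9 | 2-[4-(benzyloxy)-3-(4,4,5,5-tetramethyl-1,3,2-dioxaborolan-2-yl)phenyl]-5,7-dimethoxychromen-4-one | COc1cc(OC)c2c(=O)cc(-c3ccc(OCc4ccccc4)c(B4OC(C)(C)C(C)(C)O4)c3)oc2c1
F6 | step 10 | 5-O-methylputraflavone | COc1ccc(-c2cc(=O)c3c(O)cc(O)c(-c4cc(-c5cc(=O)c6c(OC)cc(OC)cc6o5)ccc4O)c3o2)cc1
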